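The target is cut at the bond between the spiro carbon and the neighbouring alkene carbon of the cyclohexene ring (ring B). The key step exploits the vicinal pair spiro carbon / C(OH)CH3 carbon of the bromocyclohexane ring (ring A). A tetrasubstituted epoxide at these two carbons, carrying a 1-silyloxycyclopent-2-enyl group, is opened by a silyl triflate, and the alkenyl carbon of the five-membered ring shifts to the spiro carbon anti to the epoxide oxygen. One operation enlarges the cyclopentene to ring B, sets the spiro centre and fixes the tertiary carbinol trans to the migrated carbon. The precursor comes from enzymatically made (4R,6R)-actinol and cyclopent-2-enone.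

Key step: step 5

Remark: locants in the text are ring A = spiro carbon, C7 (C(OH)CH3), C8, C9 (CHBr), C10, C11 (C(CH3)2) and ring B = spiro carbon, C2=C3, C4 (bearing =CHBr), C5, C6 (in the spiro[5.5]undecane names C1 = C7, C3 = C9, C6 = spiro carbon, C7 to C11 = C2 to C6); it is assumed that dimethyldioxirane attacks the ring-A double bond anti to the pseudoaxial C11 methyl group, that is, on the face of the equatorial C9 silyloxy group.

Step 1
Reactants: 1 2,6,6-trimethylcyclohex-2-ene-1,4-dione (ketoisophorone)
Product: 3 (4R,6R)-4-hydroxy-2,2,6-trimethylcyclohexanone, via (6R)-levodione 2 (not isolated)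
Conditions: ene-reductase (old yellow enzyme family), then (6R)-levodione reductase (short-chain alcohol dehydrogenase), NAD(P)H (cat.), D-glucose, glucose dehydrogenase, phosphate buffer pH 7, 30 °C
Reagents that add atoms: none
Why: Enzymatic reduction cascade in which the flavin ene-reductase hydrogenates the ring C=C to set the 6R centre and the dehydrogenase then reduces only the unhindered C4 carbonyl from one face to the 4R alcohol, the future C9.

Step 2
Reactants: 3 (4R,6R)-4-hydroxy-2,2,6-trimethylcyclohexanone
Product: 4 (4R,6R)-4-(tert-butyldimethylsilyloxy)-2,2,6-trimethylcyclohexanone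
Conditions: TBSCl, imidazole, DMF, 25 °C
Reagents that add atoms: tert-butyldimethylsilyl chloride CC(C)(C)[Si](C)(C)Cl
Why: Standard silyl ether protection of the secondary alcohol, which touches no stereocentre.

Step 3
Reactants: 4 (4R,6R)-4-(tert-butyldimethylsilyloxy)-2,2,6-trimethylcyclohexanone
Product: 5 2,4,6-triisopropylbenzenesulfonylhydrazone of 4
Conditions: 2,4,6-triisopropylbenzenesulfonyl hydrazide, PPTS (cat.), THF, 4 Å molecular sieves, 40 °C
Reagents that add atoms: 2,4,6-triisopropylbenzenesulfonyl hydrazide NNS(=O)(=O)c1c(C(C)C)cc(C(C)C)cc1C(C)C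
Why: Acid-catalysed sulfonylhydrazone formation at the hindered ketone should place the N-sulfonyl group away from the gem-dimethyl carbon and syn to the only alpha-hydrogen.

Step 4
Reactants: 5 2,4,6-triisopropylbenzenesulfonylhydrazone of 4; 6 cyclopent-2-en-1-one
Product: 9 1-[(4R)-4-(tert-butyldimethylsilyloxy)-2,6,6-trimethylcyclohex-1-en-1-yl]-1-(triethylsilyloxy)cyclopent-2-ene (both epimers at the carbinol carbon), via alkenyllithium 7 (not isolated), via lithium alkoxide 8 (not isolated)
Conditions: n-BuLi (2.3 equiv), TMEDA, THF, −78 → 0 °C; then 6/CeCl3, THF, −78 °C; then Et3SiOTf, −78 → 0 °C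
Reagents that add atoms: triethylsilyl trifluoromethanesulfonate CC[Si](CC)(CC)OS(=O)(=O)C(F)(F)F
Why: The Shapiro reaction should give the tetrasubstituted alkenyllithium, which adds 1,2 to the CeCl3-activated enone before the alkoxide is silylated in the flask; the new carbinol centre forms as both epimers, which does not matter because this carbon becomes the carbonyl carbon in step 5.

Step 5
Reactants: 9 1-[(4R)-4-(tert-butyldimethylsilyloxy)-2,6,6-trimethylcyclohex-1-en-1-yl]-1-(triethylsilyloxy)cyclopent-2-ene
Product: 11 (1S,3S,6R)-3-(tert-butyldimethylsilyloxy)-1,5,5-trimethyl-1-(triethylsilyloxy)spiro[5.5]undec-7-en-11-one, via epoxide 10 (not isolated)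
Conditions: dimethyldioxirane, acetone/CH2Cl2, −40 → 0 °C; evaporate; Et3SiOTf (10 mol %), CH2Cl2, −78 °C
Reagents that add atoms: dimethyldioxirane CC1(C)OO1
Why: Dimethyldioxirane should epoxidise the electron-rich tetrasubstituted ring-A double bond in preference to the disubstituted cyclopentene bond, from the face anti to the pseudoaxial C11 methyl group. Silylation of the epoxide oxygen by Et3SiOTf then opens the C–O bond at the carbinol-bearing carbon while the alkenyl carbon of the cyclopentene shifts to it from the opposite side, and the resulting silyloxocarbenium ion passes Et3Si+ on to the next epoxide; the closest known type is the semipinacol rearrangement of a 2,3-epoxy alcohol silyl ether. Ring B is not closed by a cyclisation but grows from five to six members through this 1,2-shift, the former carbinol carbon becoming C6 (C=O) and the migrating sp2 carbon becoming C2. The spiro centre is set by inversion at the epoxide carbon (C2 anti to the C7 oxygen, the carbonyl carbon syn to it), and C7 keeps the configuration given by the epoxidation. The step needs opening at the carbinol-bearing epoxide carbon and alkenyl rather than alkyl migration; the silyloxy group (developing oxocarbenium ion) and the higher migratory aptitude of the sp2 carbon should secure both, and the silyl relay leaves the tertiary oxygen protected against retro-aldol cleavage.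

Step 6
Reactants: 11 (1S,3S,6R)-3-(tert-butyldimethylsilyloxy)-1,5,5-trimethyl-1-(triethylsilyloxy)spiro[5.5]undec-7-en-11-one
Product: 13 (1S,3S,6S)-3-(tert-butyldimethylsilyloxy)-1,5,5-trimethyl-1-(triethylsilyloxy)spiro[5.5]undec-7-ene, via tosylhydrazone 12 (not isolated)
Conditions: TsNHNH2, AcOH (cat.), EtOH, 60 °C; evaporate; catecholborane, CHCl3, 0 → 25 °C; then NaOAc·3H2O, reflux
Reagents that add atoms: none
Why: Reductive deoxygenation of a tosylhydrazone (hydride from catecholborane, then acetate-induced loss of sulfinate and N2) should turn the C6 carbonyl into CH2 under nearly neutral conditions, and the C2=C3 bond cannot shift because it is not conjugated with the hydrazone.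

Step 7
Reactants: 13 (1S,3S,6S)-3-(tert-butyldimethylsilyloxy)-1,5,5-trimethyl-1-(triethylsilyloxy)spiro[5.5]undec-7-ene
Product: 14 (1S,3S,6S)-3-(tert-butyldimethylsilyloxy)-1,5,5-trimethyl-1-(triethylsilyloxy)spiro[5.5]undec-7-en-9-one
Conditions: Rh2(cap)4 (cap = caprolactamate, 1 mol %), t-BuOOH, K2CO3, CH2Cl2, 25 °C
Reagents that add atoms: tert-butyl hydroperoxide CC(C)(C)OO
Why: Allylic oxidation by tert-butylperoxyl radicals should attack C4, the only allylic C–H position because the other allylic atom is the quaternary spiro carbon, and give the 4,4-disubstituted cyclohexenone.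

Step 8
Reactants: 14 (1S,3S,6S)-3-(tert-butyldimethylsilyloxy)-1,5,5-trimethyl-1-(triethylsilyloxy)spiro[5.5]undec-7-en-9-one
Product: 15 (1S,3S,6S,9Z)-9-(bromomethylidene)-3-(tert-butyldimethylsilyloxy)-1,5,5-trimethyl-1-(triethylsilyloxy)spiro[5.5]undec-7-ene
Conditions: Ph3P(CH2Br)Br, NaN(SiMe3)2, THF, −78 °C; then 14, −78 → 25 °C
Reagents that add atoms: (bromomethyl)triphenylphosphonium bromide [Br-].BrC[P+](c1ccccc1)(c1ccccc1)c1ccccc1
Why: Wittig bromomethylenation of the enone carbonyl, in which the bromine should settle on the side of the flat sp2 C3–H and away from the C5 methylene (as it prefers the less encumbered alpha-carbon of cyclohexanones), giving the Z bromoalkene; this preference is the weakest stereochemical argument of the route, and any E isomer would be removed by chromatography.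

Step 9
Reactants: 15 (1S,3S,6S,9Z)-9-(bromomethylidene)-3-(tert-butyldimethylsilyloxy)-1,5,5-trimethyl-1-(triethylsilyloxy)spiro[5.5]undec-7-ene
Product: 16 (1S,3S,6S,9Z)-9-(bromomethylidene)-1,5,5-trimethylspiro[5.5]undec-7-ene-1,3-diol
Conditions: Bu4NF, THF, 0 → 50 °C
Reagents that add atoms: none
Why: Fluoride-induced desilylation should free both alcohols, and the tertiary alkoxide cannot fragment because no carbonyl group is left.

Step 10
Reactants: 16 (1S,3S,6S,9Z)-9-(bromomethylidene)-1,5,5-trimethylspiro[5.5]undec-7-ene-1,3-diol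
Product: 17 (1S,3R,6S,9Z)-3-bromo-9-(bromomethylidene)-1,5,5-trimethylspiro[5.5]undec-7-en-1-ol
Conditions: CBr4, PPh3, pyridine, CH2Cl2, 0 → 25 °C
Reagents that add atoms: carbon tetrabromide BrC(Br)(Br)Br
Why: In the Appel reaction the secondary C9 alcohol, axial in the reacting chair, should be displaced by bromide with inversion (SN2) to the equatorial 9R bromide, while the tertiary C7 alcohol on the same face cannot attack from the rear and stays untouched.

Compound list
1 | 2,6,6-trimethylcyclohex-2-ene-1,4-dione (ketoisophorone) | CC1=CC(=O)CC(C)(C)C1=O | starting material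
2 | (6R)-2,2,6-trimethylcyclohexane-1,4-dione ((6R)-levodione) | C[C@@H]1CC(=O)CC(C)(C)C1=O | intermediate
3 | (4R,6R)-4-hydroxy-2,2,6-trimethylcyclohexanone ((4R,6R)-actinol) | C[C@@H]1C[C@@H](O)CC(C)(C)C1=O | intermediate
4 | (4R,6R)-4-(tert-butyldimethylsilyloxy)-2,2,6-trimethylcyclohexanone | C[C@@H]1C[C@@H](O[Si](C)(C)C(C)(C)C)CC(C)(C)C1=O | intermediate
5 | 2,4,6-triisopropylbenzenesulfonylhydrazone of 4 | C[C@@H]1C[C@@H](O[Si](C)(C)C(C)(C)C)CC(C)(C)C1=NNS(=O)(=O)c2c(C(C)C)cc(C(C)C)cc2C(C)C | intermediate
6 | cyclopent-2-en-1-one | O=C1C=CCC1 | starting material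
7 | (4R)-4-(tert-butyldimethylsilyloxy)-2,6,6-trimethylcyclohex-1-en-1-yllithium | [Li]C1=C(C)C[C@@H](O[Si](C)(C)C(C)(C)C)CC1(C)C | intermediate
8 | lithium 1-[(4R)-4-(tert-butyldimethylsilyloxy)-2,6,6-trimethylcyclohex-1-en-1-yl]cyclopent-2-en-1-olate (both carbinol epimers) | [Li]OC1(C=CCC1)C2=C(C)C[C@@H](O[Si](C)(C)C(C)(C)C)CC2(C)C | intermediate
9 | 1-[(4R)-4-(tert-butyldimethylsilyloxy)-2,6,6-trimethylcyclohex-1-en-1-yl]-1-(triethylsilyloxy)cyclopent-2-ene (both carbinol epimers) | CC[Si](CC)(CC)OC1(C=CCC1)C2=C(C)C[C@@H](O[Si](C)(C)C(C)(C)C)CC2(C)C | intermediate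
10 | epoxide of 9 at the ring-A double bond, oxirane oxygen cis to the C9 silyloxy group (both carbinol epimers) | CC1(C)C[C@H](O[Si](C)(C)C(C)(C)C)C[C@]2(C)O[C@]12C3(O[Si](CC)(CC)CC)C=CCC3 | intermediate
11 | (1S,3S,6R)-3-(tert-butyldimethylsilyloxy)-1,5,5-trimethyl-1-(triethylsilyloxy)spiro[5.5]undec-7-en-11-one | CC1(C)C[C@H](O[Si](C)(C)C(C)(C)C)C[C@](C)(O[Si](CC)(CC)CC)[C@@]12C=CCCC2=O | intermediate
12 | p-toluenesulfonylhydrazone of 11 | CC1(C)C[C@H](O[Si](C)(C)C(C)(C)C)C[C@](C)(O[Si](CC)(CC)CC)[C@@]12C=CCCC2=NNS(=O)(=O)c3ccc(C)cc3 | intermediate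
13 | (1S,3S,6S)-3-(tert-butyldimethylsilyloxy)-1,5,5-trimethyl-1-(triethylsilyloxy)spiro[5.5]undec-7-ene | CC1(C)C[C@H](O[Si](C)(C)C(C)(C)C)C[C@](C)(O[Si](CC)(CC)CC)[C@@]12C=CCCC2 | intermediate
14 | (1S,3S,6S)-3-(tert-butyldimethylsilyloxy)-1,5,5-trimethyl-1-(triethylsilyloxy)spiro[5.5]undec-7-en-9-one | CC1(C)C[C@H](O[Si](C)(C)C(C)(C)C)C[C@](C)(O[Si](CC)(CC)CC)[C@@]12C=CC(=O)CC2 | intermediate
15 | (1S,3S,6S,9Z)-9-(bromomethylidene)-3-(tert-butyldimethylsilyloxy)-1,5,5-trimethyl-1-(triethylsilyloxy)spiro[5.5]undec-7-ene | CC1(C)C[C@H](O[Si](C)(C)C(C)(C)C)C[C@](C)(O[Si](CC)(CC)CC)[C@@]12C=C/C(=C\Br)CC2 | intermediate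
16 | (1S,3S,6S,9Z)-9-(bromomethylidene)-1,5,5-trimethylspiro[5.5]undec-7-ene-1,3-diol | CC1(C)C[C@H](O)C[C@](C)(O)[C@@]12C=C/C(=C\Br)CC2 | intermediate
17 | (1S,3R,6S,9Z)-3-bromo-9-(bromomethylidene)-1,5,5-trimethylspiro[5.5]undec-7-en-1-ol | CC1(C)C[C@@H](Br)C[C@](C)(O)[C@@]12C=C/C(=C\Br)CC2 | target

Total step count: 10. Longest linear sequence: 10 steps (from 1; cyclopent-2-en-1-one 6 enters in step 4).

Steps most likely to fail:

Step 8. The ylide may add with little preference for placing bromine on the C3 side, so the geometry of the exocyclic double bond may be poorly controlled. The fallback sets out from 14 and comes back at 15. Corey–Fuchs-type dibromoolefination (CBr4, PPh3, toluene, 80 °C) would give the 1,1-dibromodiene F1, in which no geometry has to be set. Hydrogenolysis with Bu3SnH and Pd(PPh3)4 (cat.) should then remove the bromine that lies trans to the conjugating C2=C3 unit, the C–Br bond preferred for oxidative addition in 1,1-dibromo-1,3-dienes, and leave the Z bromide 15.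

Step 5. The epoxidation may take place on both faces of the hindered double bond, and the silyl-triggered opening may occur at the methyl-bearing epoxide carbon or compete with ionisation of the allylic silyl ether. The fallback sets out from 5 and 6 and comes back at 11. The Shapiro addition is quenched with NH4Cl instead of the silyl triflate to give the free carbinol F2. Epoxidation with m-CPBA/NaHCO3, guided by hydrogen bonding to the tertiary hydroxyl within the same conformational bias of ring A, would give the epoxy alcohol F3. BF3·OEt2 at −78 °C should trigger the semipinacol shift of the free epoxy alcohol to the beta-hydroxy ketone F4, which is silylated (Et3SiOTf, 2,6-lutidine) to 11.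

Step 6. Condensation of the sulfonyl hydrazide with the carbonyl group next to the crowded spiro centre may be slow or incomplete, or the reduction may stop before loss of nitrogen. The fallback sets out from 11 and comes back at 13. LiAlH4 reduction would give the C6 alcohol F5, and 1,1'-thiocarbonyldiimidazole/DMAP would convert it into the imidazolide F6. Barton–McCombie deoxygenation (Bu3SnH, AIBN, toluene, 110 °C) should then give 13.

Further compounds
F1 | step 8 | (1S,3S,6S)-9-(dibromomethylidene)-3-(tert-butyldimethylsilyloxy)-1,5,5-trimethyl-1-(triethylsilyloxy)spiro[5.5]undec-7-ene | CC1(C)C[C@H](O[Si](C)(C)C(C)(C)C)C[C@](C)(O[Si](CC)(CC)CC)[C@@]12C=CC(=C(Br)Br)CC2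
F2 | step 5 | 1-[(4R)-4-(tert-butyldimethylsilyloxy)-2,6,6-trimethylcyclohex-1-en-1-yl]cyclopent-2-en-1-ol (both carbinol epimers) | OC1(C=CCC1)C2=C(C)C[C@@H](O[Si](C)(C)C(C)(C)C)CC2(C)C
F3 | step 5 | epoxide of F2 at the ring-A double bond, oxirane oxygen cis to the C9 silyloxy group | CC1(C)C[C@H](O[Si](C)(C)C(C)(C)C)C[C@]2(C)O[C@]12C3(O)C=CCC3
F4 | step 5 | (1S,3S,6R)-3-(tert-butyldimethylsilyloxy)-1-hydroxy-1,5,5-trimethylspiro[5.5]undec-7-en-11-one | CC1(C)C[C@H](O[Si](C)(C)C(C)(C)C)C[C@](C)(O)[C@@]12C=CCCC2=O
F5 | step 6 | C11 alcohol from reduction of 11 (either epimer at the new carbinol carbon) | CC1(C)C[C@H](O[Si](C)(C)C(C)(C)C)C[C@](C)(O[Si](CC)(CC)CC)[C@@]12C=CCCC2O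
F6 | step 6 | O-alkyl 1H-imidazole-1-carbothioate of F5 | CC1(C)C[C@H](O[Si](C)(C)C(C)(C)C)C[C@](C)(O[Si](CC)(CC)CC)[C@@]12C=CCCC2OC(=S)n3ccnc3
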